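Assumption: 1,3,5-tris(benzyloxy)benzene (7), the Reformatsky reagent 9 (ether solution) and (2R)-2-methylbutanoic acid (22) are taken as purchasable; 22 has the R configuration that the target needs.

## Analysis of the target

The target has no fused rings: three fully substituted benzene rings are joined in a row by two methylene bridges, ring A–CH2–ring B–CH2–ring C. Ring B is a phloroglucinol (hydroxyls at B2, B4, B6) with the (2R)-2-methylbutanoyl group at B1 and the bridges at B3 and B5. Rings A and C share one pattern: the bridge carbon (A1, C1) sits between two hydroxyls (A2/A6, C2/C6), followed by a C-methyl (A3, C3), the only methyl ether (A4, C4) and an acyl group (A5 acetyl, C5 2-methylpropanoyl). The single stereocentre is the α-carbon of the ring B ketone; it has no partner, so only its absolute configuration matters, but it can be lost by enolisation. Sensitive features are the seven phenols (oxidation as phenolates), the diarylmethane links between electron-rich rings (reversible through ortho-quinone methides), and the methyl ethers next to chelating carbonyls (cleaved by hard Lewis acids). The difficulty is that three phloroglucinol nuclei must be told apart, that the methylated oxygen is not the one ordinary methylation chooses (the hydroxyl para to the acyl group reacts first), and that rings A and C differ only in their acyl group, which rules out a symmetric dimerisation. The strategy rests on ring A: if A6, A3, A4 and A5 come from one four-carbon unit that already carries the methyl and the methoxy group, and A1 and A2 from an alkyne, the methyl ether at A4 is fixed by construction and the oxygens at A2, A4 and A6 emerge differently masked.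

## Retrosynthetic reasoning

The last bond to form is B5–CH2 of the bridge to ring C, which divides target 35 into nucleophile 26 and Mannich base 33. The cut is placed here because each half then has exactly one reactive site: 26 has a single aromatic C–H (B5), and 33 has one latent electrophilic carbon, released as ortho-quinone methide 34. The forward step must alkylate carbon under near-neutral conditions without touching the stereocentre.

Mannich base 33 goes back to ketone 32 by removing the aminomethyl group from its only free ring carbon. The O–CH3 bond of 32 is cut next: in 31 and 30 the two more accessible hydroxyls are masked as sulfonates, so that methylation can only reach the hydroxyl wedged between methyl and acyl. Triol 29 comes from 27 and 28 by acylation at one of two equivalent positions.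

In 26 the B1–acyl bond is cut. This is done at the protected stage (24 from 21 and acid 22 through mixed anhydride 23) because ring A of 21 has no C–H left, so an acyl electrophile can only enter ring B, whose two free positions are equivalent. Only acid is present in that step, so the purchased stereocentre is not exposed to base. Removing the silyl group (25) and the benzyl groups (26) follows; benzyl ethers were chosen for ring B because hydrogenolysis releases no electrophile that could attack the free phloroglucinol.

The acetyl group of 21 is disconnected at A5 to iodide 18 and stannane 19 (through enol ether 20), and 18 to phenol 17. A5 is the only open carbon of ring A, and the free A6 hydroxyl makes ring A far more reactive than the neutral ring B. An O-acetylation followed by a photochemical acyl shift was not used, since the aryl benzyl ethers of ring B absorb and cleave under the same light, and a Lewis-acid shift would strip them.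

Ring A of 17 is taken apart at A6–A1 and A2–A3, with A5–A6 as the ring-closing bond, giving cyclobutenone 6 and siloxyalkyne 12 (through 13, 14, 15 and 16). This cut places methyl and methoxy in one small building block and needs no reagent, only heat, so the benzyl ethers and ring B are not at risk. The forward reaction has to join the benzyl-bearing alkyne carbon to the ketene carbonyl carbon.

Siloxyalkyne 12 comes from ester 10 through ynolate 11, which adds one carbon and turns the ester carbon into an alkyne carbon. Ester 10 is cut at the aryl–CH2 bond to bromide 8 and zinc enolate 9, and 8 comes from 7.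

Cyclobutenone 6 is reached from 5 by alkoxy exchange, 5 from 4 by reductive dechlorination, and 4 from 1 and 2 through ketene 3 by [2+2] cycloaddition.

## Alternatives that were turned down

Alternative 1: Ring C, not ring A, would be built on a ring B benzyl unit by cutting C1–C6 and C4–C5.
- Key step: the precursors are cyclohexadiene A1 (2-{[4-methoxy-3-methyl-2-(trimethylsilyloxy)cyclohexa-1,3-dien-1-yl]methyl}-1,3,5-tris(benzyloxy)benzene) and bromo ynone A2 (1-bromo-4-methylpent-1-yn-3-one). A [4+2] cycloaddition is followed by Alder–Rickert cycloreversion, in which the bicyclo[2.2.2]octadiene loses its two-carbon bridge, to give arene A3 (1-(2-bromo-6-methoxy-5-methyl-4-(trimethylsilyloxy)-3-{[2,4,6-tris(benzyloxy)phenyl]methyl}phenyl)-2-methylpropan-1-one).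
- For: the acyl group arrives with the ring, and the push–pull diene matches the ynone in polarity. On acyl economy this is stronger than the chosen route.
- Against: both diene termini of A1 are fully substituted, so two quaternary bridgeheads must form. A1 needs a 1,3-dione in which one oxygen is methylated and the other silylated, which is the same oxygen-differentiation problem moved earlier. A3 carries bromine where a hydroxyl is needed, on a hexasubstituted ring.
- Comparison: the chosen route takes the methyl ether from building block 6 with no regiochemical decision, and every oxygen arrives at its final oxidation level.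

Alternative 2: Ring B would be formed last by cutting B1–B2.
- Key step: the open-chain precursor is A4 (methyl (8R)-2-{[3-acetyl-2,6-bis(benzyloxy)-4-methoxy-5-methylphenyl]methyl}-4-{[2,6-bis(benzyloxy)-4-methoxy-3-methyl-5-(2-methylpropanoyl)phenyl]methyl}-8-methyl-3,5,7-trioxodecanoate). A magnesium alkoxide would drive the Claisen condensation of the methylene between the two ketones onto the ester, and enolisation would give A5 (the target with benzyl ethers on the four outer-ring hydroxyls).
- For: it is the most convergent plan. Both bridges and all acyl groups are in place before ring B exists, and no late bridge formation or ring B acylation is needed. On these points it is stronger.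
- Against: A4 is a triketo ester with two bulky α-benzyl branches and is hard to assemble. It can also close through oxygen or by aldol paths. Its stereocentre lies α to a ketone and is exposed to alkoxide throughout the cyclisation.
- Comparison: the chosen route introduces the stereocentre under acid-only conditions and uses simple aromatic chemistry after the ring synthesis.

Alternative 3: Ring A would be made by a [3+3] union, cutting A1–A2 and A4–A5.
- Key step: the partners are bis(silyl enol ether) A6 (2-[3,5-bis(trimethylsilyloxy)hexa-2,4-dien-1-yl]-1,3,5-tris(benzyloxy)benzene) and acid chloride A7 (3,3-dimethoxy-2-methylprop-2-enoyl chloride). Under a strong chlorotitanium Lewis acid the terminal diene carbon attacks the acid chloride carbon and the central carbon attacks the ketene acetal carbon, with loss of alcohol, giving A8 (1-(2,4-dihydroxy-6-methoxy-5-methyl-3-{[2,4,6-tris(benzyloxy)phenyl]methyl}phenyl)ethan-1-one).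
- For: the acetyl group is already in place and both hydroxyls are free, which saves steps 8, 9 and the desilylation. On step count it is stronger.
- Against: the Lewis acid meets three benzyl ethers on the most nucleophilic arene of the molecule, and A7 can acylate ring B. The reverse pairing of the reacting carbons would put the methyl ether next to the bridge. A7 is a labile reagent.
- Comparison: the chosen benzannulation needs only heat, and its orientation follows from the strong polarisation of 12. The price is two later steps for the acetyl group.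

Key step: step 7

## Route

Step 1
Reactants: 1 trichloroacetyl chloride; 2 1-ethoxyprop-1-yne
Product: 4 4,4-dichloro-3-ethoxy-2-methylcyclobut-2-en-1-one, via dichloroketene 3 (not isolated)
Conditions: Zn–Cu couple, Et2O/DME, rt
Reagents that add atoms: none
Why: Zinc dehalogenation of 1 gives ketene 3, which undergoes [2+2] cycloaddition with the electron-rich ynol ether 2; the methyl-bearing alkyne carbon bonds to the ketene carbonyl carbon, so ethoxy ends at C3 and methyl at C2.

Step 2
Reactants: 4 4,4-dichloro-3-ethoxy-2-methylcyclobut-2-en-1-one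
Product: 5 3-ethoxy-2-methylcyclobut-2-en-1-one
Conditions: Zn dust, AcOH, TMEDA, EtOH, 0 °C → rt
Reagents that add atoms: none
Why: Buffered zinc reduction removes both chlorines α to the carbonyl through zinc enolates (reductive dehalogenation of an α,α-dichloroketone) without opening the strained vinylogous ester.

Step 3
Reactants: 5 3-ethoxy-2-methylcyclobut-2-en-1-one
Product: 6 3-methoxy-2-methylcyclobut-2-en-1-one
Conditions: MeOH (solvent), TsOH (cat.), rt
Reagents that add atoms: methanol, CO
Why: Acid-catalysed addition–elimination at C3 of the vinylogous ester (transetherification) should exchange ethoxy for methoxy, driven by the solvent excess; room temperature keeps the ring below its electrocyclic opening.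

Step 4
Reactants: 7 1,3,5-tris(benzyloxy)benzene
Product: 8 2-bromo-1,3,5-tris(benzyloxy)benzene
Conditions: NBS, CH2Cl2, −10 °C → 0 °C
Reagents that add atoms: N-bromosuccinimide, O=C1CCC(=O)N1Br
Why: Electrophilic aromatic bromination of a trialkoxybenzene with three equivalent positions; one equivalent of reagent at low temperature should stop at the monobromide.

Step 5
Reactants: 8 2-bromo-1,3,5-tris(benzyloxy)benzene; 9 (2-ethoxy-2-oxoethyl)zinc bromide
Product: 10 ethyl 2-[2,4,6-tris(benzyloxy)phenyl]acetate
Conditions: Pd2(dba)3 (cat.), XPhos (cat.), THF, 60 °C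
Reagents that add atoms: none
Why: Negishi-type cross-coupling of a Reformatsky zinc enolate with an aryl bromide on zerovalent palladium; the bulky biaryl phosphine is chosen for the doubly ortho-substituted, electron-rich bromide, and the neutral zinc enolate leaves the ester and benzyl ethers alone.

Step 6
Reactants: 10 ethyl 2-[2,4,6-tris(benzyloxy)phenyl]acetate
Product: 12 triisopropyl({3-[2,4,6-tris(benzyloxy)phenyl]prop-1-yn-1-yl}oxy)silane, via lithium ynolate 11 (not isolated)
Conditions: CH2Br2, lithium 2,2,6,6-tetramethylpiperidide, THF, −78 °C; LiN(SiMe3)2; n-BuLi, −78 °C → rt; iPr3SiCl, −78 °C → rt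
Reagents that add atoms: dibromomethane, BrCBr; chlorotriisopropylsilane, CC(C)[Si](Cl)(C(C)C)C(C)C
Why: Kowalski ester homologation stopped at the ynolate: LiCHBr2 adds to the ester, the dibromoketone enolate undergoes bromine–lithium exchange and 1,2-shift of the arylmethyl group to give 11, and the bulky silyl chloride reacts at oxygen to give the siloxyalkyne.

Step 7
Reactants: 6 3-methoxy-2-methylcyclobut-2-en-1-one; 12 triisopropyl({3-[2,4,6-tris(benzyloxy)phenyl]prop-1-yn-1-yl}oxy)silane
Product: 17 5-methoxy-4-methyl-3-[(triisopropylsilyl)oxy]-2-{[2,4,6-tris(benzyloxy)phenyl]methyl}phenol, via vinylketene 13 (not isolated), via vinylcyclobutenone 14 (not isolated), via dienylketene 15 (not isolated), via cyclohexadienone 16 (not isolated)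
Conditions: toluene, 80 °C then 110 °C, sealed tube, 6 in slight excess
Reagents that add atoms: none
Why: Heating opens 6 by 4π-electrocyclic cleavage of its C1–C4 bond to vinylketene 13. Siloxyalkyne 12, whose benzyl-bearing carbon is made nucleophilic by the oxygen donor, adds across the ketene C=C in a [2+2] cycloaddition with that carbon bonding to the ketene carbonyl carbon, giving 14 and the new bonds A6–A1 and A2–A3. 14 opens (4π) to dienylketene 15, and a thermal disrotatory 6π-electrocyclisation between the ketene carbon and the methylene terminus closes the six-membered ring A (bond A5–A6) as 16, which tautomerises to phenol 17. The closest known reaction is the Danheiser benzannulation of cyclobutenones with siloxyalkynes to resorcinol monosilyl ethers. No stereocentre is set: the quaternary carbon of 14 is racemic and disappears on aromatisation. The selectivity needed is the orientation of the [2+2] step, secured by the polarisation of 12 against the electrophilic ketene carbon; it places the benzyl carbon between the free hydroxyl and the siloxy group, while methyl and methoxy arrive already adjacent from 6. Only the isomer of 15 with the methoxyvinyl group cis to the ketene can cyclise, but opening of 14 is reversible, so material should funnel through it. The conditions are neutral, so the benzyl ethers and the electron-rich ring B are not touched.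

Step 8
Reactants: 17 5-methoxy-4-methyl-3-[(triisopropylsilyl)oxy]-2-{[2,4,6-tris(benzyloxy)phenyl]methyl}phenol
Product: 18 2-iodo-3-methoxy-4-methyl-5-[(triisopropylsilyl)oxy]-6-{[2,4,6-tris(benzyloxy)phenyl]methyl}phenol
Conditions: I2 (1.0 equiv), morpholine, CH2Cl2, 0 °C
Reagents that add atoms: iodine, [I][I]
Why: Electrophilic iodination of a phenol by the mild iodine–amine complex; A5 is the only free carbon of ring A and is activated by the free A6 hydroxyl, whereas the neutral triether ring B should not react with this weak electrophile.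

Step 9
Reactants: 18 2-iodo-3-methoxy-4-methyl-5-[(triisopropylsilyl)oxy]-6-{[2,4,6-tris(benzyloxy)phenyl]methyl}phenol; 19 tributyl(1-ethoxyethenyl)stannane
Product: 21 1-(2-hydroxy-6-methoxy-5-methyl-4-[(triisopropylsilyl)oxy]-3-{[2,4,6-tris(benzyloxy)phenyl]methyl}phenyl)ethan-1-one, via enol ether 20 (not isolated)
Conditions: Pd(PPh3)4 (cat.), CuI (cat.), DMF, 80 °C; then 1 M HCl, THF, rt
Reagents that add atoms: water, O
Why: Stille coupling with an α-alkoxyvinylstannane as acetyl equivalent, copper co-catalysis helping the hindered transmetallation; mild aqueous acid hydrolyses enol ether 20 to the methyl ketone and leaves the silyl and benzyl ethers in place.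

Step 10
Reactants: 21 1-(2-hydroxy-6-methoxy-5-methyl-4-[(triisopropylsilyl)oxy]-3-{[2,4,6-tris(benzyloxy)phenyl]methyl}phenyl)ethan-1-one; 22 (2R)-2-methylbutanoic acid
Product: 24 (2R)-1-[3-({3-acetyl-2-hydroxy-4-methoxy-5-methyl-6-[(triisopropylsilyl)oxy]phenyl}methyl)-2,4,6-tris(benzyloxy)phenyl]-2-methylbutan-1-one, via mixed anhydride 23 (not isolated)
Conditions: 22, (CF3CO)2O, CH2Cl2, 0 °C; then 21, 0 °C → rt
Reagents that add atoms: none
Why: Friedel–Crafts acylation of a trialkoxybenzene by a mixed carboxylic–trifluoroacetic anhydride without metal Lewis acid; ring A has no C–H, the two free positions of ring B are equivalent, and the first acyl group deactivates the ring against a second. No base is present, so the stereocentre of 22 should be carried over unchanged.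

Step 11
Reactants: 24 (2R)-1-[3-({3-acetyl-2-hydroxy-4-methoxy-5-methyl-6-[(triisopropylsilyl)oxy]phenyl}methyl)-2,4,6-tris(benzyloxy)phenyl]-2-methylbutan-1-one
Product: 25 (2R)-1-[3-({3-acetyl-2,6-dihydroxy-4-methoxy-5-methylphenyl}methyl)-2,4,6-tris(benzyloxy)phenyl]-2-methylbutan-1-one
Conditions: Bu4NF, AcOH, THF, 0 °C
Reagents that add atoms: none
Why: Fluoride cleavage of an aryl silyl ether, made easy by the para acetyl group; acetic acid buffers the fluoride so that the ketone α-stereocentre is not enolised.

Step 12
Reactants: 25 (2R)-1-[3-({3-acetyl-2,6-dihydroxy-4-methoxy-5-methylphenyl}methyl)-2,4,6-tris(benzyloxy)phenyl]-2-methylbutan-1-one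
Product: 26 (2R)-1-[3-({3-acetyl-2,6-dihydroxy-4-methoxy-5-methylphenyl}methyl)-2,4,6-trihydroxyphenyl]-2-methylbutan-1-one
Conditions: H2 (1 atm), Pd/C, EtOAc/MeOH, rt
Reagents that add atoms: none
Why: Catalytic hydrogenolysis of aryl benzyl ethers; the chelated aryl ketones, the diarylmethane link and the methyl ether are inert, and the only by-product is a hydrocarbon that cannot attack the free phloroglucinol.

Step 13
Reactants: 27 2-methylbenzene-1,3,5-triol; 28 2-methylpropanoyl chloride
Product: 29 2-methyl-1-(2,4,6-trihydroxy-3-methylphenyl)propan-1-one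
Conditions: AlCl3, PhNO2/CH2Cl2, rt → 50 °C; aq. HCl work-up
Reagents that add atoms: none
Why: Friedel–Crafts acylation of a phloroglucinol; the two free positions are equivalent and the product is deactivated against a second acylation.

Step 14
Reactants: 29 2-methyl-1-(2,4,6-trihydroxy-3-methylphenyl)propan-1-one
Product: 30 1-[2-hydroxy-3-methyl-4,6-bis(4-methylbenzenesulfonyloxy)phenyl]-2-methylpropan-1-one
Conditions: TsCl (2.05 equiv), K2CO3, acetone, reflux
Reagents that add atoms: 4-methylbenzenesulfonyl chloride, Cc1ccc(cc1)S(Cl)(=O)=O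
Why: O-Sulfonylation takes the most acidic para hydroxyl first and then the ortho hydroxyl next to ring hydrogen; the hydroxyl wedged between methyl and acyl is the most hindered and stays chelated to the carbonyl.

Step 15
Reactants: 30 1-[2-hydroxy-3-methyl-4,6-bis(4-methylbenzenesulfonyloxy)phenyl]-2-methylpropan-1-one
Product: 31 1-[2-methoxy-3-methyl-4,6-bis(4-methylbenzenesulfonyloxy)phenyl]-2-methylpropan-1-one
Conditions: MeI, K2CO3, DMF, 50 °C
Reagents that add atoms: iodomethane, CI
Why: Williamson methylation of the one remaining phenol; a polar solvent and warming overcome the chelation, and the aryl sulfonates do not react.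

Step 16
Reactants: 31 1-[2-methoxy-3-methyl-4,6-bis(4-methylbenzenesulfonyloxy)phenyl]-2-methylpropan-1-one
Product: 32 1-(4,6-dihydroxy-2-methoxy-3-methylphenyl)-2-methylpropan-1-one
Conditions: KOH, MeOH/H2O, reflux; then aq. HCl
Reagents that add atoms: none
Why: Saponification of aryl sulfonates by attack at sulfur, helped by the ortho and para acyl group that stabilises the departing phenolates; the methyl ether is untouched.

Step 17
Reactants: 32 1-(4,6-dihydroxy-2-methoxy-3-methylphenyl)-2-methylpropan-1-one
Product: 33 1-{3-[(dimethylamino)methyl]-2,4-dihydroxy-6-methoxy-5-methylphenyl}-2-methylpropan-1-one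
Conditions: CH2=NMe2+ I− (Eschenmoser's salt), Et3N, CH2Cl2, 0 °C → rt
Reagents that add atoms: N,N-dimethylmethyleneiminium iodide, C=[N+](C)C.[I-]
Why: Mannich aminomethylation with a preformed iminium salt at the only free ring carbon, which lies between two hydroxyls; the stoichiometric salt avoids the methylene-bridged dimer that free formaldehyde would give.

Step 18
Reactants: 26 (2R)-1-[3-({3-acetyl-2,6-dihydroxy-4-methoxy-5-methylphenyl}methyl)-2,4,6-trihydroxyphenyl]-2-methylbutan-1-one; 33 1-{3-[(dimethylamino)methyl]-2,4-dihydroxy-6-methoxy-5-methylphenyl}-2-methylpropan-1-one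
Product: 35 (2R)-1-[3-({3-acetyl-2,6-dihydroxy-4-methoxy-5-methylphenyl}methyl)-5-{[2,6-dihydroxy-4-methoxy-3-methyl-5-(2-methylpropanoyl)phenyl]methyl}-2,4,6-trihydroxyphenyl]-2-methylbutan-1-one (target), via ortho-quinone methide 34 (not isolated)
Conditions: 1,4-dioxane, 90 °C, argon
Reagents that add atoms: none
Why: Thermal loss of the amine from the ortho-hydroxybenzylamine gives quinone methide 34, which is captured in a conjugate addition by B5, the only aromatic C–H in either partner; O-alkylation is reversible and should drain to the C–C product. The liberated amine turns the ring B ketone into a vinylogous carboxylate, which protects the α-stereocentre from enolisation.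

## Compound list

1 | trichloroacetyl chloride | ClC(=O)C(Cl)(Cl)Cl | starting material
2 | 1-ethoxyprop-1-yne | CCOC#CC | starting material
3 | dichloroketene | ClC(Cl)=C=O | intermediate (not isolated)
4 | 4,4-dichloro-3-ethoxy-2-methylcyclobut-2-en-1-one | CCOC1=C(C)C(=O)C1(Cl)Cl | intermediate
5 | 3-ethoxy-2-methylcyclobut-2-en-1-one | CCOC1=C(C)C(=O)C1 | intermediate
6 | 3-methoxy-2-methylcyclobut-2-en-1-one | COC1=C(C)C(=O)C1 | intermediate
7 | 1,3,5-tris(benzyloxy)benzene | c1ccc(COc2cc(OCc3ccccc3)cc(OCc3ccccc3)c2)cc1 | starting material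
8 | 2-bromo-1,3,5-tris(benzyloxy)benzene | Brc1c(OCc2ccccc2)cc(OCc2ccccc2)cc1OCc1ccccc1 | intermediate
9 | (2-ethoxy-2-oxoethyl)zinc bromide | CCOC(=O)C[Zn]Br | starting material
10 | ethyl 2-[2,4,6-tris(benzyloxy)phenyl]acetate | CCOC(=O)Cc1c(OCc2ccccc2)cc(OCc2ccccc2)cc1OCc1ccccc1 | intermediate
11 | lithium 3-[2,4,6-tris(benzyloxy)phenyl]prop-1-yn-1-olate | [Li+].[O-]C#CCc1c(OCc2ccccc2)cc(OCc2ccccc2)cc1OCc1ccccc1 | intermediate (not isolated)
12 | triisopropyl({3-[2,4,6-tris(benzyloxy)phenyl]prop-1-yn-1-yl}oxy)silane | CC(C)[Si](C(C)C)(C(C)C)OC#CCc1c(OCc2ccccc2)cc(OCc2ccccc2)cc1OCc1ccccc1 | intermediate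
13 | 3-methoxy-2-methylbuta-1,3-dien-1-one | C=C(OC)C(C)=C=O | intermediate (not isolated)
14 | 4-(1-methoxyethenyl)-4-methyl-3-[(triisopropylsilyl)oxy]-2-{[2,4,6-tris(benzyloxy)phenyl]methyl}cyclobut-2-en-1-one (racemic) | C=C(OC)C1(C)C(O[Si](C(C)C)(C(C)C)C(C)C)=C(Cc2c(OCc3ccccc3)cc(OCc3ccccc3)cc2OCc2ccccc2)C1=O | intermediate (not isolated)
15 | (3E)-5-methoxy-4-methyl-3-[(triisopropylsilyl)oxy]-2-{[2,4,6-tris(benzyloxy)phenyl]methyl}hexa-1,3,5-trien-1-one | O=C=C(Cc1c(OCc2ccccc2)cc(OCc2ccccc2)cc1OCc1ccccc1)/C(O[Si](C(C)C)(C(C)C)C(C)C)=C(C)\C(OC)=C | intermediate (not isolated)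
16 | 5-methoxy-4-methyl-3-[(triisopropylsilyl)oxy]-2-{[2,4,6-tris(benzyloxy)phenyl]methyl}cyclohexa-2,4-dien-1-one | O=C1CC(OC)=C(C)C(O[Si](C(C)C)(C(C)C)C(C)C)=C1Cc1c(OCc2ccccc2)cc(OCc2ccccc2)cc1OCc1ccccc1 | intermediate (not isolated)
17 | 5-methoxy-4-methyl-3-[(triisopropylsilyl)oxy]-2-{[2,4,6-tris(benzyloxy)phenyl]methyl}phenol | Oc1cc(OC)c(C)c(O[Si](C(C)C)(C(C)C)C(C)C)c1Cc1c(OCc2ccccc2)cc(OCc2ccccc2)cc1OCc1ccccc1 | intermediate
18 | 2-iodo-3-methoxy-4-methyl-5-[(triisopropylsilyl)oxy]-6-{[2,4,6-tris(benzyloxy)phenyl]methyl}phenol | Oc1c(I)c(OC)c(C)c(O[Si](C(C)C)(C(C)C)C(C)C)c1Cc1c(OCc2ccccc2)cc(OCc2ccccc2)cc1OCc1ccccc1 | intermediate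
19 | tributyl(1-ethoxyethenyl)stannane | CCCC[Sn](CCCC)(CCCC)C(=C)OCC | starting material
20 | 2-(1-ethoxyethenyl)-3-methoxy-4-methyl-5-[(triisopropylsilyl)oxy]-6-{[2,4,6-tris(benzyloxy)phenyl]methyl}phenol | CCOC(=C)c1c(O)c(Cc2c(OCc3ccccc3)cc(OCc3ccccc3)cc2OCc2ccccc2)c(O[Si](C(C)C)(C(C)C)C(C)C)c(C)c1OC | intermediate (not isolated)
21 | 1-(2-hydroxy-6-methoxy-5-methyl-4-[(triisopropylsilyl)oxy]-3-{[2,4,6-tris(benzyloxy)phenyl]methyl}phenyl)ethan-1-one | CC(=O)c1c(O)c(Cc2c(OCc3ccccc3)cc(OCc3ccccc3)cc2OCc2ccccc2)c(O[Si](C(C)C)(C(C)C)C(C)C)c(C)c1OC | intermediate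
22 | (2R)-2-methylbutanoic acid | CC[C@@H](C)C(=O)O | starting material
23 | (2R)-2-methylbutanoic trifluoroacetic anhydride | CC[C@@H](C)C(=O)OC(=O)C(F)(F)F | intermediate (not isolated)
24 | (2R)-1-[3-({3-acetyl-2-hydroxy-4-methoxy-5-methyl-6-[(triisopropylsilyl)oxy]phenyl}methyl)-2,4,6-tris(benzyloxy)phenyl]-2-methylbutan-1-one | CC[C@@H](C)C(=O)c1c(OCc2ccccc2)cc(OCc2ccccc2)c(Cc2c(O)c(C(C)=O)c(OC)c(C)c2O[Si](C(C)C)(C(C)C)C(C)C)c1OCc1ccccc1 | intermediate
25 | (2R)-1-[3-({3-acetyl-2,6-dihydroxy-4-methoxy-5-methylphenyl}methyl)-2,4,6-tris(benzyloxy)phenyl]-2-methylbutan-1-one | CC[C@@H](C)C(=O)c1c(OCc2ccccc2)cc(OCc2ccccc2)c(Cc2c(O)c(C(C)=O)c(OC)c(C)c2O)c1OCc1ccccc1 | intermediate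
26 | (2R)-1-[3-({3-acetyl-2,6-dihydroxy-4-methoxy-5-methylphenyl}methyl)-2,4,6-trihydroxyphenyl]-2-methylbutan-1-one | CC[C@@H](C)C(=O)c1c(O)cc(O)c(Cc2c(O)c(C(C)=O)c(OC)c(C)c2O)c1O | intermediate
27 | 2-methylbenzene-1,3,5-triol (2,4,6-trihydroxytoluene) | Cc1c(O)cc(O)cc1O | starting material
28 | 2-methylpropanoyl chloride | CC(C)C(Cl)=O | starting material
29 | 2-methyl-1-(2,4,6-trihydroxy-3-methylphenyl)propan-1-one | CC(C)C(=O)c1c(O)cc(O)c(C)c1O | intermediate
30 | 1-[2-hydroxy-3-methyl-4,6-bis(4-methylbenzenesulfonyloxy)phenyl]-2-methylpropan-1-one | CC(C)C(=O)c1c(O)c(C)c(OS(=O)(=O)c2ccc(C)cc2)cc1OS(=O)(=O)c1ccc(C)cc1 | intermediate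
31 | 1-[2-methoxy-3-methyl-4,6-bis(4-methylbenzenesulfonyloxy)phenyl]-2-methylpropan-1-one | CC(C)C(=O)c1c(OC)c(C)c(OS(=O)(=O)c2ccc(C)cc2)cc1OS(=O)(=O)c1ccc(C)cc1 | intermediate
32 | 1-(4,6-dihydroxy-2-methoxy-3-methylphenyl)-2-methylpropan-1-one | CC(C)C(=O)c1c(OC)c(C)c(O)cc1O | intermediate
33 | 1-{3-[(dimethylamino)methyl]-2,4-dihydroxy-6-methoxy-5-methylphenyl}-2-methylpropan-1-one | CC(C)C(=O)c1c(O)c(CN(C)C)c(O)c(C)c1OC | intermediate
34 | 5-hydroxy-3-methoxy-4-methyl-6-methylidene-2-(2-methylpropanoyl)cyclohexa-2,4-dien-1-one | C=C1C(O)=C(C)C(OC)=C(C(=O)C(C)C)C1=O | intermediate (not isolated)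
35 | (2R)-1-[3-({3-acetyl-2,6-dihydroxy-4-methoxy-5-methylphenyl}methyl)-5-{[2,6-dihydroxy-4-methoxy-3-methyl-5-(2-methylpropanoyl)phenyl]methyl}-2,4,6-trihydroxyphenyl]-2-methylbutan-1-one | CC[C@@H](C)C(=O)c1c(O)c(Cc2c(O)c(C)c(OC)c(C(C)=O)c2O)c(O)c(Cc2c(O)c(C)c(OC)c(C(=O)C(C)C)c2O)c1O | target

## Step count and least certain steps

Total: 18 steps. Longest linear sequence: 10 steps (steps 4–12 and 18 from 7; the branch from 1 and 2 through steps 1–3 and 7–12, 18 is equally long). The ring C branch (steps 13–17) joins at step 18.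

**Step 7 (key step).**
- Risk: the donor-stabilised cyclobutenone may open too slowly at temperatures that 12 tolerates. The ketene could then dimerise or acylate the product phenol before the alkyne captures it.
- Fallback (sets out from 12, returns at 17): the same ketene 13 is generated at room temperature by a photochemical Wolff rearrangement, the second-generation form of the benzannulation.
  - Lithiated methyl vinyl ether, (1-methoxyethenyl)lithium F1, is added to N-methoxy-N-methylpropanamide to give 2-methoxypent-1-en-3-one F2.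
  - Deacylative diazo transfer follows: LiN(SiMe3)2 and 2,2,2-trifluoroethyl trifluoroacetate give 1,1,1-trifluoro-5-methoxy-3-methylhex-5-ene-2,4-dione F3, and methanesulfonyl azide with Et3N gives 2-diazo-4-methoxypent-4-en-3-one F4.
  - Irradiation of F4 with 12 in CH2Cl2, then warming to 80 °C, should pass through 13–16 to 17.

**Step 6.**
- Risk: proton transfer from the arylacetate CH2 to the carbenoid base may compete with addition to the ester carbonyl. Excess alkyllithium on warming could also rearrange a benzyl ether.
- Fallback (sets out from 8, returns at 12): the ynolate is made by oxidising an acetylide, which involves no ester.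
  - Bromine–lithium exchange (n-BuLi, THF, −78 °C) gives [2,4,6-tris(benzyloxy)phenyl]lithium F5.
  - CuBr·SMe2 (cat.) and 3-bromo-1-(trimethylsilyl)prop-1-yne give trimethyl{3-[2,4,6-tris(benzyloxy)phenyl]prop-1-yn-1-yl}silane F6.
  - K2CO3 in MeOH gives 1,3,5-tris(benzyloxy)-2-(prop-2-yn-1-yl)benzene F7.
  - n-BuLi gives {3-[2,4,6-tris(benzyloxy)phenyl]prop-1-yn-1-yl}lithium F8, which lithium tert-butyl peroxide oxidises to ynolate 11; iPr3SiOTf then gives 12.

**Step 8.**
- Risk: iodination may also occur at the two free carbons of ring B, or the electron-rich phenol may be oxidised.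
- Fallback (sets out from 17, returns at 21, replacing steps 8 and 9): a formylation that works only through a magnesium phenoxide and so cannot touch ring B.
  - MgCl2, Et3N and paraformaldehyde in MeCN at reflux give 2-hydroxy-6-methoxy-5-methyl-4-[(triisopropylsilyl)oxy]-3-{[2,4,6-tris(benzyloxy)phenyl]methyl}benzaldehyde F9.
  - MeMgBr in THF at 0 °C gives 2-(1-hydroxyethyl)-3-methoxy-4-methyl-5-[(triisopropylsilyl)oxy]-6-{[2,4,6-tris(benzyloxy)phenyl]methyl}phenol F10.
  - MnO2 in CH2Cl2 oxidises F10 to 21.

**Step 10.**
- Risk: acylation at a carbon flanked by two benzyloxy groups may be slow. The chelated A6 hydroxyl could be esterified, the liberated acid could cause benzyl loss, or the configuration could erode.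
- Fallback (sets out from 21, returns at 26): the classical acylation of the free phloroglucinol.
  - H2 with Pd/C gives 1-(2-hydroxy-6-methoxy-5-methyl-4-[(triisopropylsilyl)oxy]-3-[(2,4,6-trihydroxyphenyl)methyl]phenyl)ethan-1-one F11.
  - Bu4NF with AcOH gives 1-{2,4-dihydroxy-6-methoxy-5-methyl-3-[(2,4,6-trihydroxyphenyl)methyl]phenyl}ethan-1-one F12.
  - 22 with oxalyl chloride and catalytic DMF gives (2R)-2-methylbutanoyl chloride F13.
  - F12 and F13 with AlCl3 in PhNO2/CH2Cl2 at 0 °C give 26; ring A has no free carbon and the two ring B positions are equivalent.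

**Step 14.**
- Risk: discrimination between the two ortho hydroxyls may be insufficient, or a third sulfonylation may occur.
- Fallback (sets out from 29, returns at 32): a much bulkier silyl electrophile sharpens the steric choice, and methylation is done without base.
  - iPr3SiCl and imidazole in DMF give 1-{2-hydroxy-3-methyl-4,6-bis[(triisopropylsilyl)oxy]phenyl}-2-methylpropan-1-one F14.
  - Mitsunobu methylation (MeOH, PPh3, diisopropyl azodicarboxylate) gives 1-{2-methoxy-3-methyl-4,6-bis[(triisopropylsilyl)oxy]phenyl}-2-methylpropan-1-one F15.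
  - Bu4NF gives 32.

**Step 18.**
- Risk: at the temperature needed to expel the amine, the quinone methide may condense with itself, the existing bridge may scramble by retro-addition, or the polyphenolates may be oxidised by air.
- Fallback (sets out from 33, returns at 35): the leaving group is improved so that the quinone methide forms at room temperature.
  - MeI in acetone converts 33 into [2,6-dihydroxy-4-methoxy-3-methyl-5-(2-methylpropanoyl)phenyl]-N,N,N-trimethylmethanaminium iodide F16.
  - F16 is stirred with 26 and iPr2NEt in MeCN at rt to give 35.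

## Further compounds

F1 | step 7 | (1-methoxyethenyl)lithium | [Li]C(=C)OC
F2 | step 7 | 2-methoxypent-1-en-3-one | C=C(OC)C(=O)CC
F3 | step 7 | 1,1,1-trifluoro-5-methoxy-3-methylhex-5-ene-2,4-dione | C=C(OC)C(=O)C(C)C(=O)C(F)(F)F
F4 | step 7 | 2-diazo-4-methoxypent-4-en-3-one | C=C(OC)C(=O)C(C)=[N+]=[N-]
F5 | step 6 | [2,4,6-tris(benzyloxy)phenyl]lithium | [Li]c1c(OCc2ccccc2)cc(OCc2ccccc2)cc1OCc1ccccc1
F6 | step 6 | trimethyl{3-[2,4,6-tris(benzyloxy)phenyl]prop-1-yn-1-yl}silane | C[Si](C)(C)C#CCc1c(OCc2ccccc2)cc(OCc2ccccc2)cc1OCc1ccccc1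
F7 | step 6 | 1,3,5-tris(benzyloxy)-2-(prop-2-yn-1-yl)benzene | C#CCc1c(OCc2ccccc2)cc(OCc2ccccc2)cc1OCc1ccccc1
F8 | step 6 | {3-[2,4,6-tris(benzyloxy)phenyl]prop-1-yn-1-yl}lithium | [Li]C#CCc1c(OCc2ccccc2)cc(OCc2ccccc2)cc1OCc1ccccc1
F9 | step 8 | 2-hydroxy-6-methoxy-5-methyl-4-[(triisopropylsilyl)oxy]-3-{[2,4,6-tris(benzyloxy)phenyl]methyl}benzaldehyde | O=Cc1c(O)c(Cc2c(OCc3ccccc3)cc(OCc3ccccc3)cc2OCc2ccccc2)c(O[Si](C(C)C)(C(C)C)C(C)C)c(C)c1OC
F10 | step 8 | 2-(1-hydroxyethyl)-3-methoxy-4-methyl-5-[(triisopropylsilyl)oxy]-6-{[2,4,6-tris(benzyloxy)phenyl]methyl}phenol (racemic) | CC(O)c1c(O)c(Cc2c(OCc3ccccc3)cc(OCc3ccccc3)cc2OCc2ccccc2)c(O[Si](C(C)C)(C(C)C)C(C)C)c(C)c1OC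
F11 | step 10 | 1-(2-hydroxy-6-methoxy-5-methyl-4-[(triisopropylsilyl)oxy]-3-[(2,4,6-trihydroxyphenyl)methyl]phenyl)ethan-1-one | CC(=O)c1c(O)c(Cc2c(O)cc(O)cc2O)c(O[Si](C(C)C)(C(C)C)C(C)C)c(C)c1OC
F12 | step 10 | 1-{2,4-dihydroxy-6-methoxy-5-methyl-3-[(2,4,6-trihydroxyphenyl)methyl]phenyl}ethan-1-one | CC(=O)c1c(O)c(Cc2c(O)cc(O)cc2O)c(O)c(C)c1OC
F13 | step 10 | (2R)-2-methylbutanoyl chloride | CC[C@@H](C)C(Cl)=O
F14 | step 14 | 1-{2-hydroxy-3-methyl-4,6-bis[(triisopropylsilyl)oxy]phenyl}-2-methylpropan-1-one | CC(C)C(=O)c1c(O)c(C)c(O[Si](C(C)C)(C(C)C)C(C)C)cc1O[Si](C(C)C)(C(C)C)C(C)C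
F15 | step 14 | 1-{2-methoxy-3-methyl-4,6-bis[(triisopropylsilyl)oxy]phenyl}-2-methylpropan-1-one | CC(C)C(=O)c1c(OC)c(C)c(O[Si](C(C)C)(C(C)C)C(C)C)cc1O[Si](C(C)C)(C(C)C)C(C)C
F16 | step 18 | [2,6-dihydroxy-4-methoxy-3-methyl-5-(2-methylpropanoyl)phenyl]-N,N,N-trimethylmethanaminium iodide | CC(C)C(=O)c1c(O)c(C[N+](C)(C)C)c(O)c(C)c1OC.[I-]
A1 | alternative 1 | 2-{[4-methoxy-3-methyl-2-(trimethylsilyloxy)cyclohexa-1,3-dien-1-yl]methyl}-1,3,5-tris(benzyloxy)benzene | COC1=C(C)C(O[Si](C)(C)C)=C(Cc2c(OCc3ccccc3)cc(OCc3ccccc3)cc2OCc2ccccc2)CC1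
A2 | alternative 1 | 1-bromo-4-methylpent-1-yn-3-one | CC(C)C(=O)C#CBr
A3 | alternative 1 | 1-(2-bromo-6-methoxy-5-methyl-4-(trimethylsilyloxy)-3-{[2,4,6-tris(benzyloxy)phenyl]methyl}phenyl)-2-methylpropan-1-one | CC(C)C(=O)c1c(OC)c(C)c(O[Si](C)(C)C)c(Cc2c(OCc3ccccc3)cc(OCc3ccccc3)cc2OCc2ccccc2)c1Br
A4 | alternative 2 | methyl (8R)-2-{[3-acetyl-2,6-bis(benzyloxy)-4-methoxy-5-methylphenyl]methyl}-4-{[2,6-bis(benzyloxy)-4-methoxy-3-methyl-5-(2-methylpropanoyl)phenyl]methyl}-8-methyl-3,5,7-trioxodecanoate | COC(=O)C(Cc1c(OCc2ccccc2)c(C)c(OC)c(C(C)=O)c1OCc1ccccc1)C(=O)C(Cc1c(OCc2ccccc2)c(C)c(OC)c(C(=O)C(C)C)c1OCc1ccccc1)C(=O)CC(=O)[C@H](C)CC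
A5 | alternative 2 | (2R)-1-[3-{[3-acetyl-2,6-bis(benzyloxy)-4-methoxy-5-methylphenyl]methyl}-5-{[2,6-bis(benzyloxy)-4-methoxy-3-methyl-5-(2-methylpropanoyl)phenyl]methyl}-2,4,6-trihydroxyphenyl]-2-methylbutan-1-one | CC[C@@H](C)C(=O)c1c(O)c(Cc2c(OCc3ccccc3)c(C)c(OC)c(C(C)=O)c2OCc2ccccc2)c(O)c(Cc2c(OCc3ccccc3)c(C)c(OC)c(C(=O)C(C)C)c2OCc2ccccc2)c1O
A6 | alternative 3 | 2-[3,5-bis(trimethylsilyloxy)hexa-2,4-dien-1-yl]-1,3,5-tris(benzyloxy)benzene | CC(O[Si](C)(C)C)=CC(O[Si](C)(C)C)=CCc1c(OCc2ccccc2)cc(OCc2ccccc2)cc1OCc1ccccc1
A7 | alternative 3 | 3,3-dimethoxy-2-methylprop-2-enoyl chloride | COC(OC)=C(C)C(=O)Cl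
A8 | alternative 3 | 1-(2,4-dihydroxy-6-methoxy-5-methyl-3-{[2,4,6-tris(benzyloxy)phenyl]methyl}phenyl)ethan-1-one | CC(=O)c1c(OC)c(C)c(O)c(Cc2c(OCc3ccccc3)cc(OCc3ccccc3)cc2OCc2ccccc2)c1O
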